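The runs are simulated for substances that don't exist.

Start from the small charge of the south-east run, then the larger one of the south-west run; the flask holds more starting material than either.

| flask | starting material | gas phase | remark | time |
|---|---|---|---|---|
| south-east | 0.10 M | 54 mM (held) | run made earlier |  |
| south-west | 0.15 M | 54 mM (held) | run made earlier |  |
| flask | 0.20 M | 54 mM (held) |  | 8.0 h |

| run | time / h | target / % | starting material / % |
|---|---|---|---|
| south-east | 0.667 | 0.3 | 99.5 |
| south-east | 1.33 | 2.1 | 97.9 |
| south-east | 2.00 | 3.7 | 96.1 |
| south-east | 3.00 | 6.6 | 93.4 |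
| south-east | 4.00 | 9.2 | 89.7 |
| south-east | 5.00 | 11.8 | 87.3 |
| south-west | 0.250 | 0 | 99.3 |
| south-west | 0.667 | 0.5 | 99.1 |
| south-west | 1.33 | 1.9 | 98.2 |
| south-west | 2.00 | 3.8 | 96.4 |
| south-west | 3.00 | 5.9 | 93.1 |
| south-west | 4.00 | 9.2 | 89.8 |
| south-west | 5.00 | 11.0 | 87.7 |

(scatter of a reading: 0.3 percentage points)

- at the start none of the gas phase is in solution

* how much target there is at 8.0 h, in percent of the starting material charged
* concentration of dissolved gas in solution at 8.0 h, in percent of saturation

Read the starting-material column as fractions of the charge. Between 2.00 h and 5.00 h, the south-east fraction falls from 96.1% to 87.3%, a logarithmic slope of 0.0320 h⁻¹. The south-west rows at those times, 96.4% and 87.7%, give 0.0315 h⁻¹. The two slopes match, so take their mean, k′ = 0.0318 h⁻¹, the fraction of the remaining starting material lost per hour, a pseudo-first-order constant, and assume it holds at the flask's charge.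

Now run the rows at 2.00 h back to the full charge: the line starts after a lag of 0.797 h. Then read the last rows, target over starting material gone: 91.2%.

My reckoning for the flask at 8.0 h leaves 79.5% of the starting material and gives 18.7% of target. I read k′ as a rate constant times the gas level, and I put no number of my own on the saturation.

The forecast says 18.5% of target and 95% of saturation: “Dissolved gas should therefore sit near 95% of saturation”.

The flask gives 17.2% of target, with 80% of the starting material left. Its dissolved gas stands at 67.3% of saturation.

    gas phase ⇌ dissolved gas, rate k1*(csat - [dissolved gas]) (kL = 1.90 × 10⁻⁴ s⁻¹)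
    starting material + dissolved gas → target (k = 2.40 × 10⁻⁴ M⁻¹ s⁻¹)
    dissolved gas + target → over-reacted product (k = 2.10 × 10⁻⁴ M⁻¹ s⁻¹)
    target → over-reaction product A (k = 1.10 × 10⁻⁸ s⁻¹)
    2 dissolved gas → self-condensation product (k = 5.90 × 10⁻⁴ M⁻¹ s⁻¹)
    dissolved gas + target → over-reaction product B (k = 1.10 × 10⁻⁴ M⁻¹ s⁻¹)

In the flask, target is 86.0% of the starting material gone, against the 91.2% read from the runs. Carry k′ and the lag to the same flask read at 15 h, all amounts held: they leave 63.7% of the starting material and, with 91.2%, give 33.1% of target. That flask holds 64% of the starting material, 6.13% of over-reacted product, 3.21% of over-reaction product B and 26.4% of target.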